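**Retrosynthetic overview**

- Feature: on the benzene ring (C1 formyl, C2 hydroxyl) the C5 substituent is a CH2–CH(OH)–CMe2OH unit, that is a terminal epoxide opened at its CH2, and it sits directly ortho to the E-alkenyl chain on C6, whose other neighbour C1 is already substituted. This vicinal alkyl/alkenyl pair beside a blocked position is what palladium/norbornene (Catellani) chemistry on a C6 iodide delivers.
- Key disconnection: C5–CH2 and C6–C1' are formed in one operation from aryl iodide 4, epoxide 8 and chain olefin 16, giving benzoate 17. The end game is CO2Me → CH2OH → CHO, then global acid deprotection.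
- 4 comes from 3-iodophenol (MOM ether, lithiation between I and O, ClCO2Me). 8 comes from 2-methylbut-3-en-2-ol (silylation, epoxidation, hydrolytic kinetic resolution).
- 16 comes from cross-metathesis of the L-tartrate-derived divinyl dioxolane 15 (C3', C4') with the TBS ether 12 of (S)-hept-6-en-2-ol, itself from (S)-propylene oxide (C10').
- No ring is formed: the benzene ring is bought and the dioxolane is only a protecting group.

Key step: step 10

Assumption: the (R,R)-cobalt salen catalyst is taken to leave the S epoxide 8, as it does for epichlorohydrin and methyl glycidate, which have the same spatial arrangement (the S,S catalyst would be used if the sense proved opposite); a shift of the triethylsilyl group between the two neighbouring side-chain oxygens under basic conditions would be without consequence, since both are freed together at the end.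

**Step 1**
Reactants: 1 3-iodophenol
Product: 2 1-iodo-3-(methoxymethoxy)benzene
Conditions: MOMCl, i-Pr2NEt, CH2Cl2, 0 °C → rt
Reagents that add atoms: chloromethyl methyl ether (MOMCl), COCCl
Why: O-alkylation of the phenol (Williamson type) installs the acetal ether that later directs ortho-lithiation and falls off in acid.

**Step 2**
Reactants: 2 1-iodo-3-(methoxymethoxy)benzene
Product: 4 methyl 2-iodo-6-(methoxymethoxy)benzoate, via aryllithium 3 (not isolated)
Conditions: LiN(i-Pr)2 (1.1 equiv), THF, −78 °C; then ClCO2Me (3 equiv), −78 °C → rt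
Reagents that add atoms: methyl chloroformate, COC(Cl)=O
Why: Directed ortho-metalation removes the most acidic proton, the one flanked by the MOM ether and iodine, with an amide base that does not exchange the iodide, and the chelated aryllithium is acylated at −78 °C before aryne formation or halogen migration can set in.

**Step 3**
Reactants: 5 2-methylbut-3-en-2-ol
Product: 6 triethyl[(2-methylbut-3-en-2-yl)oxy]silane
Conditions: Et3SiOTf, 2,6-lutidine, CH2Cl2, −78 → 0 °C
Reagents that add atoms: triethylsilyl triflate, CC[Si](CC)(CC)OS(=O)(=O)C(F)(F)F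
Why: Silylation of the hindered tertiary alcohol with a silyl triflate and a hindered pyridine base is fast at low temperature and leaves the olefin alone.

**Step 4**
Reactants: 6 triethyl[(2-methylbut-3-en-2-yl)oxy]silane
Product: 7 racemic triethyl{[2-(oxiran-2-yl)propan-2-yl]oxy}silane
Conditions: mCPBA (2 equiv), CH2Cl2, rt → 40 °C
Reagents that add atoms: 3-chloroperbenzoic acid (mCPBA), OOC(=O)c1cccc(Cl)c1
Why: Prilezhaev epoxidation of the only olefin gives the terminal epoxide as a racemate, slowly because the olefin is monosubstituted, while the silyl ether survives the peracid.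

**Step 5**
Reactants: 7 racemic triethyl{[2-(oxiran-2-yl)propan-2-yl]oxy}silane
Product: 8 triethyl({2-[(2S)-oxiran-2-yl]propan-2-yl}oxy)silane
Conditions: (R,R)-(salen)Co(OAc) (2 mol%; trivalent cobalt, salen = N,N'-bis(3,5-di-tert-butylsalicylidene)cyclohexane-1,2-diamine dianion), H2O (0.55 equiv), THF (minimal), 0 °C → rt
Reagents that add atoms: none
Why: Jacobsen hydrolytic kinetic resolution: the chiral cobalt salen complex delivers water to the CH2 of the R epoxide much faster than to its enantiomer, so the S epoxide, which becomes the side-chain carbinol of the target, is recovered while the R enantiomer leaves as the diol.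

**Step 6**
Reactants: 9 (S)-propylene oxide; 10 but-3-enylmagnesium bromide
Product: 11 (2S)-hept-6-en-2-ol
Conditions: CuI (10 mol%), THF, −40 → 0 °C
Reagents that add atoms: none
Why: Copper-catalysed Grignard opening of the epoxide occurs at the unsubstituted CH2, so the S stereocentre (C10' of the target) is carried over untouched.

**Step 7**
Reactants: 11 (2S)-hept-6-en-2-ol
Product: 12 tert-butyl{[(2S)-hept-6-en-2-yl]oxy}dimethylsilane
Conditions: TBSCl, imidazole, DMF, rt
Reagents that add atoms: tert-butyldimethylsilyl chloride, CC(C)(C)[Si](C)(C)Cl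
Why: Standard imidazole-mediated silylation of the secondary alcohol gives an ether that tolerates metathesis, palladium catalysis and hydride.

**Step 8**
Reactants: 13 dimethyl (4R,5R)-2,2-dimethyl-1,3-dioxolane-4,5-dicarboxylate
Product: 15 (4S,5S)-4,5-diethenyl-2,2-dimethyl-1,3-dioxolane, via dioxolane-4,5-dicarbaldehyde 14 (not isolated)
Conditions: i-Bu2AlH (2.1 equiv), toluene, −78 °C; then Ph3P=CH2 (from Ph3PCH3Br, KOt-Bu, THF), −78 °C → rt; aq potassium sodium tartrate
Reagents that add atoms: methyltriphenylphosphonium bromide (CH2 donor through its ylide), C[P+](c1ccccc1)(c1ccccc1)c1ccccc1.[Br-]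
Why: Half-reduction of both esters to aluminium hemiacetals at −78 °C followed by Wittig methylenation in the same flask avoids isolating the epimerisable dialdehyde; both stereocentres come from L-tartrate, and the descriptors change from R to S only through the priority rules.

**Step 9**
Reactants: 12 tert-butyl{[(2S)-hept-6-en-2-yl]oxy}dimethylsilane; 15 (4S,5S)-4,5-diethenyl-2,2-dimethyl-1,3-dioxolane (3 equiv)
Product: 16 tert-butyl({(2S,6E)-7-[(4S,5S)-5-ethenyl-2,2-dimethyl-1,3-dioxolan-4-yl]hept-6-en-2-yl}oxy)dimethylsilane
Conditions: second-generation Hoveyda–Grubbs catalyst (5 mol%), CH2Cl2, 40 °C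
Reagents that add atoms: none
Why: Olefin cross-metathesis joins the terminal olefin of 12 to one of the two equivalent vinyl groups of 15, whose excess holds back double coupling, and should favour the E olefin under thermodynamic control without touching any stereocentre (Z isomer and doubly coupled diene would be removed by chromatography).

**Step 10**
Reactants: 4 methyl 2-iodo-6-(methoxymethoxy)benzoate; 8 triethyl({2-[(2S)-oxiran-2-yl]propan-2-yl}oxy)silane (2.5 equiv); 16 tert-butyl({(2S,6E)-7-[(4S,5S)-5-ethenyl-2,2-dimethyl-1,3-dioxolan-4-yl]hept-6-en-2-yl}oxy)dimethylsilane (2 equiv)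
Product: 17 methyl 2-[(E)-2-{(4S,5S)-5-[(1E,6S)-6-(tert-butyldimethylsilyloxy)hept-1-en-1-yl]-2,2-dimethyl-1,3-dioxolan-4-yl}ethenyl]-3-[(2S)-2-hydroxy-3-methyl-3-(triethylsilyloxy)butyl]-6-(methoxymethoxy)benzoate
Conditions: Pd(OAc)2 (10 mol%), XPhos (20 mol%), potassium 5-norbornene-2-carboxylate (1.5 equiv; from the commercial acid and KOH), NMP, 70 °C
Reagents that add atoms: none
Why: Proposed new method: zerovalent palladium adds to the C–I bond of 4, the norbornene carboxylate inserts, and C–H palladation at the only free ortho carbon (C5 of the target, the other ortho position carrying CO2Me) gives an aryl–norbornyl palladacycle of divalent palladium that opens epoxide 8 by SN2 attack at its unhindered CH2; reductive elimination from the tetravalent palladium alkoxide forms the aryl–CH2 bond, the now doubly ortho-substituted intermediate extrudes norbornene, and the aryl–palladium species inserts the terminal CH=CH2 of 16 and loses the benzylic β-hydrogen. The closest known reaction is the palladium/norbornene ortho-alkylation of aryl iodides with epoxides that is terminated by Heck coupling with acrylates; termination with an unactivated olefin carrying an allylic acetal, as here, has not been shown. No ring is closed and no stereocentre is created: the S carbinol of 8 is retained because only its CH2–O bond is broken, the dioxolane and silyloxy centres of 16 lie outside the reacting atoms, and the new aryl–CH=CH bond is E through syn insertion followed by syn β-hydride elimination to the conjugated styrene. The step needs site selectivity for C5, which the norbornene relay and the blocked second ortho position secure, and it needs the intermolecular Heck step to beat C–O reductive elimination of the side-chain alkoxide (dihydrobenzofuran), premature Heck coupling of 4 and β-hydride elimination toward the dioxolane C–H; excess 8 and 16, the bulky XPhos ligand and the carboxylate/carboxylic acid buffer that keeps the new hydroxyl protonated are chosen for this. The internal trans olefin of 16 is disubstituted and should not compete for insertion.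

**Step 11**
Reactants: 17 the benzoate from step 10
Product: 18 {2-[(E)-2-{(4S,5S)-5-[(1E,6S)-6-(tert-butyldimethylsilyloxy)hept-1-en-1-yl]-2,2-dimethyl-1,3-dioxolan-4-yl}ethenyl]-3-[(2S)-2-hydroxy-3-methyl-3-(triethylsilyloxy)butyl]-6-(methoxymethoxy)phenyl}methanol
Conditions: LiAlH4, THF, 0 °C → rt
Reagents that add atoms: none
Why: Hydride reduction of the hindered methyl ester to the benzylic alcohol leaves the acetals, silyl ethers and both olefins untouched.

**Step 12**
Reactants: 18 the benzylic alcohol from step 11
Product: 19 2-[(E)-2-{(4S,5S)-5-[(1E,6S)-6-(tert-butyldimethylsilyloxy)hept-1-en-1-yl]-2,2-dimethyl-1,3-dioxolan-4-yl}ethenyl]-3-[(2S)-2-hydroxy-3-methyl-3-(triethylsilyloxy)butyl]-6-(methoxymethoxy)benzaldehyde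
Conditions: MnO2 (activated, excess), CH2Cl2, rt
Reagents that add atoms: none
Why: MnO2 oxidises only the benzylic alcohol, so the unactivated secondary alcohol of the side chain remains and no over-oxidation to the acid occurs.

**Step 13**
Reactants: 19 the benzaldehyde from step 12
Product: 20 3-[(2S)-2,3-dihydroxy-3-methylbutyl]-6-hydroxy-2-[(1E,3S,4S,5E,10S)-3,4,10-trihydroxyundeca-1,5-dien-1-yl]benzaldehyde (CNP0348098.1)
Conditions: aq HCl (2 M), THF, rt → 40 °C
Reagents that add atoms: none
Why: Acid hydrolysis cleaves the aryl MOM acetal, the dioxolane and both silyl ethers in one operation, and no stereocentre is touched because only acetal C–O and Si–O bonds are broken.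

**Compound list**

1 | 3-iodophenol | Oc1cccc(I)c1 | starting material
2 | 1-iodo-3-(methoxymethoxy)benzene | COCOc1cccc(I)c1 | intermediate
3 | [2-iodo-6-(methoxymethoxy)phenyl]lithium (forms in the flask) | [Li]c1c(I)cccc1OCOC | intermediate
4 | methyl 2-iodo-6-(methoxymethoxy)benzoate | COC(=O)c1c(I)cccc1OCOC | intermediate
5 | 2-methylbut-3-en-2-ol | C=CC(C)(C)O | starting material
6 | triethyl[(2-methylbut-3-en-2-yl)oxy]silane | C=CC(C)(C)O[Si](CC)(CC)CC | intermediate
7 | racemic triethyl{[2-(oxiran-2-yl)propan-2-yl]oxy}silane | CC[Si](CC)(CC)OC(C)(C)C1CO1 | intermediate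
8 | triethyl({2-[(2S)-oxiran-2-yl]propan-2-yl}oxy)silane | C1[C@H](O1)C(C)(C)O[Si](CC)(CC)CC | intermediate
9 | (S)-propylene oxide | C[C@H]1CO1 | starting material
10 | but-3-enylmagnesium bromide | C=CCC[Mg]Br | starting material
11 | (2S)-hept-6-en-2-ol | C[C@H](O)CCCC=C | intermediate
12 | tert-butyl{[(2S)-hept-6-en-2-yl]oxy}dimethylsilane | C[C@H](O[Si](C)(C)C(C)(C)C)CCCC=C | intermediate
13 | dimethyl (4R,5R)-2,2-dimethyl-1,3-dioxolane-4,5-dicarboxylate (dimethyl 2,3-O-isopropylidene-L-tartrate) | COC(=O)[C@@H]1OC(C)(C)O[C@H]1C(=O)OC | starting material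
14 | (4R,5R)-2,2-dimethyl-1,3-dioxolane-4,5-dicarbaldehyde (forms in the flask, held as its aluminium hemiacetal) | O=C[C@@H]1OC(C)(C)O[C@H]1C=O | intermediate
15 | (4S,5S)-4,5-diethenyl-2,2-dimethyl-1,3-dioxolane | C=C[C@@H]1OC(C)(C)O[C@H]1C=C | intermediate
16 | tert-butyl({(2S,6E)-7-[(4S,5S)-5-ethenyl-2,2-dimethyl-1,3-dioxolan-4-yl]hept-6-en-2-yl}oxy)dimethylsilane | C[C@H](O[Si](C)(C)C(C)(C)C)CCC/C=C/[C@@H]1OC(C)(C)O[C@H]1C=C | intermediate
17 | methyl 2-[(E)-2-{(4S,5S)-5-[(1E,6S)-6-(tert-butyldimethylsilyloxy)hept-1-en-1-yl]-2,2-dimethyl-1,3-dioxolan-4-yl}ethenyl]-3-[(2S)-2-hydroxy-3-methyl-3-(triethylsilyloxy)butyl]-6-(methoxymethoxy)benzoate | C[C@H](O[Si](C)(C)C(C)(C)C)CCC/C=C/[C@@H]1OC(C)(C)O[C@H]1/C=C/c1c(C[C@H](O)C(C)(C)O[Si](CC)(CC)CC)ccc(OCOC)c1C(=O)OC | intermediate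
18 | benzylic alcohol of 17 (CO2Me replaced by CH2OH) | C[C@H](O[Si](C)(C)C(C)(C)C)CCC/C=C/[C@@H]1OC(C)(C)O[C@H]1/C=C/c1c(C[C@H](O)C(C)(C)O[Si](CC)(CC)CC)ccc(OCOC)c1CO | intermediate
19 | benzaldehyde of 18 (CH2OH replaced by CHO) | C[C@H](O[Si](C)(C)C(C)(C)C)CCC/C=C/[C@@H]1OC(C)(C)O[C@H]1/C=C/c1c(C[C@H](O)C(C)(C)O[Si](CC)(CC)CC)ccc(OCOC)c1C=O | intermediate
20 | 3-[(2S)-2,3-dihydroxy-3-methylbutyl]-6-hydroxy-2-[(1E,3S,4S,5E,10S)-3,4,10-trihydroxyundeca-1,5-dien-1-yl]benzaldehyde | C[C@H](O)CCC/C=C/[C@H](O)[C@@H](O)/C=C/c1c(C[C@H](O)C(C)(C)O)ccc(O)c1C=O | target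

**Step count and risks**

Total step count: 13.
Longest linear sequence: 7 steps (steps 6, 7, 9, 10, 11, 12, 13 from (S)-propylene oxide 9; equally steps 3, 4, 5, 10, 11, 12, 13 from 5).

Steps most likely to fail:

1. Step 10 (Proposed new method). What may go wrong: the side-chain alkoxide formed on epoxide opening may close onto palladium by C–O reductive elimination faster than the unactivated olefin inserts, the aryl iodide may undergo Heck coupling before ortho-alkylation, or β-hydride elimination may run toward the dioxolane C–H. The fallback uses known reactions only, sets out from epoxide 8 and olefin 16 and returns to the route at 17.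
   - Commercial 3-bromophenol F1 is converted into 1-bromo-3-(methoxymethoxy)benzene F2 (MOMCl, i-Pr2NEt).
   - F2 is iodinated para to the ether oxygen to 2-bromo-1-iodo-4-(methoxymethoxy)benzene F3 (NIS, MeCN, 60 °C).
   - F3 is lithiated between bromine and the MOM ether with LiN(i-Pr)2 at −78 °C to [2-bromo-3-iodo-6-(methoxymethoxy)phenyl]lithium F4, which is acylated with ClCO2Me to methyl 2-bromo-3-iodo-6-(methoxymethoxy)benzoate F5.
   - Selective iodine–magnesium exchange (i-PrMgCl·LiCl, THF, −40 °C) gives [2-bromo-3-(methoxycarbonyl)-4-(methoxymethoxy)phenyl]magnesium chloride F6.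
   - With CuI (10 mol%) F6 opens 8 at its CH2 to methyl 2-bromo-3-[(2S)-2-hydroxy-3-methyl-3-(triethylsilyloxy)butyl]-6-(methoxymethoxy)benzoate F7.
   - An ordinary Mizoroki–Heck reaction of the aryl bromide F7 with 16 (Pd(P(t-Bu)3)2, Cy2NMe, dioxane, 80 °C) then gives 17. The amine base leaves the hydroxyl protonated, so etherification should not compete.

2. Step 9. What may go wrong: the two vinyl groups of 15 are equivalent, so double cross-metathesis and self-metathesis of 12 compete with the single coupling, and the E/Z outcome rests only on thermodynamic preference. The fallback reverses the order of fragment union; it sets out from 4, 8, 12 and 15 and returns at 17.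
   - The three-component coupling of step 10 is run with a large excess of the cheap, volatile diene 15 in place of 16, so that only one vinyl group is arylated. This gives methyl 2-{(E)-2-[(4S,5S)-5-ethenyl-2,2-dimethyl-1,3-dioxolan-4-yl]ethenyl}-3-[(2S)-2-hydroxy-3-methyl-3-(triethylsilyloxy)butyl]-6-(methoxymethoxy)benzoate F8.
   - The single terminal olefin of F8 is then joined to excess 12 by cross-metathesis (second-generation Hoveyda–Grubbs catalyst, CH2Cl2, 40 °C) to give 17. The hindered styrene olefin should react far more slowly.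

3. Step 13. What may go wrong: acid strong enough to hydrolyse the trans-dioxolane and the aryl MOM ether may ionise the allylic C3' or C4' hydroxyl first, leading to allylic transposition or to capture of the cinnamyl cation by the side-chain hydroxyl. The fallback replaces global Brønsted-acid hydrolysis by two non-hydrolytic stages; it sets out from 19 and returns at 20.
   - Me2BBr (CH2Cl2, −78 °C, then aq NaHCO3) cleaves the MOM ether and the acetonide while the silyl ethers stay, giving 2-[(1E,3S,4S,5E,10S)-10-(tert-butyldimethylsilyloxy)-3,4-dihydroxyundeca-1,5-dien-1-yl]-6-hydroxy-3-[(2S)-2-hydroxy-3-methyl-3-(triethylsilyloxy)butyl]benzaldehyde F9.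
   - HF·pyridine buffered with pyridine (THF, 0 °C → rt) then removes both silyl groups to give 20.

**Further compounds**

F1 | step 10 | 3-bromophenol | Oc1cccc(Br)c1
F2 | step 10 | 1-bromo-3-(methoxymethoxy)benzene | COCOc1cccc(Br)c1
F3 | step 10 | 2-bromo-1-iodo-4-(methoxymethoxy)benzene | COCOc1ccc(I)c(Br)c1
F4 | step 10 | [2-bromo-3-iodo-6-(methoxymethoxy)phenyl]lithium | [Li]c1c(Br)c(I)ccc1OCOC
F5 | step 10 | methyl 2-bromo-3-iodo-6-(methoxymethoxy)benzoate | COC(=O)c1c(Br)c(I)ccc1OCOC
F6 | step 10 | [2-bromo-3-(methoxycarbonyl)-4-(methoxymethoxy)phenyl]magnesium chloride | COC(=O)c1c(Br)c([Mg]Cl)ccc1OCOC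
F7 | step 10 | methyl 2-bromo-3-[(2S)-2-hydroxy-3-methyl-3-(triethylsilyloxy)butyl]-6-(methoxymethoxy)benzoate | COC(=O)c1c(Br)c(C[C@H](O)C(C)(C)O[Si](CC)(CC)CC)ccc1OCOC
F8 | step 9 | methyl 2-{(E)-2-[(4S,5S)-5-ethenyl-2,2-dimethyl-1,3-dioxolan-4-yl]ethenyl}-3-[(2S)-2-hydroxy-3-methyl-3-(triethylsilyloxy)butyl]-6-(methoxymethoxy)benzoate | C=C[C@@H]1OC(C)(C)O[C@H]1/C=C/c1c(C[C@H](O)C(C)(C)O[Si](CC)(CC)CC)ccc(OCOC)c1C(=O)OC
F9 | step 13 | 2-[(1E,3S,4S,5E,10S)-10-(tert-butyldimethylsilyloxy)-3,4-dihydroxyundeca-1,5-dien-1-yl]-6-hydroxy-3-[(2S)-2-hydroxy-3-methyl-3-(triethylsilyloxy)butyl]benzaldehyde | C[C@H](O[Si](C)(C)C(C)(C)C)CCC/C=C/[C@H](O)[C@@H](O)/C=C/c1c(C[C@H](O)C(C)(C)O[Si](CC)(CC)CC)ccc(O)c1C=O
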